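Ring A and ring C of the 7-methoxyflavone half are cut at C4a-C5 and O1-C2, which unravels that half into a linear 3-methoxy-5,7,9-trioxonon-2-enoate hung on the 4-aryloxyphenyl group of a partly benzylated scutellarein. The feature exploited is ring A (C4a, C5, C6, C7, C8, C8a): a phloroglucinol whose oxygens on C5 and C8a are equivalent while only the C7 oxygen is methylated, exactly what the single enol ether of the chain encodes. Magnesium methoxide followed by acetic acid folds the chain by Claisen cyclisation and cyclodehydration into the second flavone. The chain is carried as its enol lactone, a 4-methoxy-2-pyranone, and set free in the flask.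

Key step: step 5

Remark on protection: a scutellarein with O5, O7 and O4' benzylated and the 6-hydroxyl free cannot be reached directly, because the chelated 5-hydroxyl is the last phenol to react. Only O7 and O4' are therefore benzylated and the 5-hydroxyl of the scutellarein half stays free throughout.

Remark on the chain: an open-chain 3-methoxy-5-oxo-2-enoate whose saturated methylene is flanked by two carbonyl-type groups is too acidic to serve as an acyl donor and lactonises readily. The chain is therefore assembled and stored as the 4-methoxy-2-pyranone 7 and opened to ester 8 only in the flask of step 5. The lactone ring fixes the ester on the same side as the chain, which is the 2E geometry of 8.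

Remark on numbering: enolates, polyanions and magnesium chelates are treated as forms of the numbered neutral compounds. Ar = 4-({7-(benzyloxy)-2-[4-(benzyloxy)phenyl]-5-hydroxy-4-oxo-4H-chromen-6-yl}oxy)phenyl.

Step 1
Reactants: 1 scutellarein (5,6,7,4'-tetrahydroxyflavone)
Product: 2 7,4'-di-O-benzylscutellarein
Conditions: BnBr (2.1 equiv), K2CO3 (2.2 equiv), DMF, 0 °C to rt, Ar
Reagents that add atoms: benzyl bromide, BrCc1ccccc1
Why: Williamson ether synthesis under acidity control: the 7- and 4'-hydroxyls are vinylogous acids conjugated with the C4 carbonyl and react first, whereas the 6-hydroxyl is flanked on both sides and the 5-hydroxyl is hydrogen-bonded to the carbonyl, so two equivalents of benzyl bromide should stop at the 7,4'-diether.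

Step 2
Reactants: 2 7,4'-di-O-benzylscutellarein; 3 methyl 4-fluorobenzoate
Product: 4 methyl 4-({7-(benzyloxy)-2-[4-(benzyloxy)phenyl]-5-hydroxy-4-oxo-4H-chromen-6-yl}oxy)benzoate (Ar-CO2Me)
Conditions: 3 (1.5 equiv), Cs2CO3 (1.5 equiv), degassed DMSO, 110 °C, Ar
Reagents that add atoms: none
Why: Nucleophilic aromatic substitution (SNAr) through a Meisenheimer adduct stabilised by the para ester; the chelated 5-hydroxyl is the poorer nucleophile, so the 6-phenoxide should displace fluoride and place the diaryl ether oxygen of the target on C6''.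

Step 3
Reactants: 5 4-methoxy-6-methyl-2H-pyran-2-one
Product: 6 4-methoxy-6-(2-oxopropyl)-2H-pyran-2-one
Conditions: LiN(i-Pr)2 (LDA, 1.1 equiv), THF, −78 °C; MeC(O)N(OMe)Me, −78 to 0 °C; AcOH
Reagents that add atoms: N-methoxy-N-methylacetamide, CON(C)C(C)=O
Why: LDA deprotonates the 6-methyl group, which is vinylogously alpha to the lactone carbonyl, and the anion adds to the amide (Weinreb ketone synthesis); the chelated tetrahedral adduct survives until the quench, so the more acidic methylene of 6 cannot consume the anion.

Step 4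
Reactants: 6 4-methoxy-6-(2-oxopropyl)-2H-pyran-2-one; 4 Ar-CO2Me
Product: 7 6-(4-Ar-2,4-dioxobutyl)-4-methoxy-2H-pyran-2-one
Conditions: 6 (3 equiv), LDA (6 equiv), THF, −78 to 0 °C; 4, −78 °C to rt; AcOH, −78 °C
Reagents that add atoms: none
Why: Crossed Claisen condensation of a dianion with a non-enolisable ester: LDA removes first a proton of the methylene between pyranone and ketone and then one of the terminal methyl, the last-formed carbanion attacks the aromatic ester of 4, and the excess dianion takes up the phenol proton of 4 and the acidic proton of the new 1,3-diketone, while the resulting lithium 5-phenoxide shields the flavone carbonyl.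

Step 5
Reactants: 7 6-(4-Ar-2,4-dioxobutyl)-4-methoxy-2H-pyran-2-one
Product: 10 7'',4'''-di-O-benzylneocryptomerin, via open-chain ester 8 (not isolated), via aryl diketone 9 (not isolated)
Conditions: Mg(OMe)2 (6 equiv), MeOH–THF, reflux; then AcOH, 100 °C
Reagents that add atoms: none
Why: Methoxide opens the enol lactone of 7 at its carbonyl and leaves the magnesium chelate of ester 8, methyl (2E)-3-methoxy-5,7,9-trioxo-9-Ar-non-2-enoate, in which the ester sits on the same side as the chain. Chain carbon C6 (the future C4a), the methylene between the C5 and C7 carbonyls, then attacks the ester carbon C1 (the future C5) in a Claisen (Dieckmann-type) condensation that closes ring A 6-exo-trig; loss of methoxide and enolisation give acylphloroglucinol 9 with its single methyl ether para to the acyl group (the future O7). In hot acetic acid one of the two equivalent ortho phenols of 9 adds to the aryl ketone (6-exo-trig) and the hemiketal loses water, which closes the pyranone ring C at O1-C2. The closest known reactions are the magnesium methoxide conversion of 6-(2-oxoalkyl)-4-methoxy-2-pyranones into 2-acyl-5-methoxyresorcinols and the acid cyclodehydration of 2-hydroxyaryl 1,3-diketones that ends a Baker-Venkataraman flavone synthesis; no stereocentre is formed. The step needs Claisen folding to win over the aldol foldings (chain C4, the future C8, onto the aryl ketone, or chain C2 onto the C7 ketone): the C7 and C9 carbonyls are tied up as a magnesium diketonate and the aryl ketone is further deactivated by its para aryloxy group, whereas the ester cannot enolise and is held next to C6 by the E double bond. Because the oxygens on C5 and C8a of 9 are equivalent only one flavone can form, and relactonisation of 8 to 7 is harmless because methoxide reopens it.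

Step 6
Reactants: 10 7'',4'''-di-O-benzylneocryptomerin
Product: 11 neocryptomerin
Conditions: H2 (1 atm), Pd/C, THF–MeOH, rt
Reagents that add atoms: none
Why: Palladium-catalysed hydrogenolysis cleaves the two benzylic C-O bonds under neutral conditions that should leave the aryl methyl ether, the diaryl ether and both pyranone rings untouched.

Compound list
1 | scutellarein, 5,6,7-trihydroxy-2-(4-hydroxyphenyl)-4H-chromen-4-one | O=c1cc(-c2ccc(O)cc2)oc2cc(O)c(O)c(O)c12 | starting material
2 | 7,4'-di-O-benzylscutellarein, 7-(benzyloxy)-2-[4-(benzyloxy)phenyl]-5,6-dihydroxy-4H-chromen-4-one | O=c1cc(-c2ccc(OCc3ccccc3)cc2)oc2cc(OCc3ccccc3)c(O)c(O)c12 | intermediate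
3 | methyl 4-fluorobenzoate | COC(=O)c1ccc(F)cc1 | starting material
4 | methyl 4-({7-(benzyloxy)-2-[4-(benzyloxy)phenyl]-5-hydroxy-4-oxo-4H-chromen-6-yl}oxy)benzoate | COC(=O)c1ccc(Oc2c(OCc3ccccc3)cc3oc(-c4ccc(OCc5ccccc5)cc4)cc(=O)c3c2O)cc1 | intermediate
5 | 4-methoxy-6-methyl-2H-pyran-2-one | COc1cc(C)oc(=O)c1 | starting material
6 | 4-methoxy-6-(2-oxopropyl)-2H-pyran-2-one | COc1cc(CC(C)=O)oc(=O)c1 | intermediate
7 | 6-{4-[4-({7-(benzyloxy)-2-[4-(benzyloxy)phenyl]-5-hydroxy-4-oxo-4H-chromen-6-yl}oxy)phenyl]-2,4-dioxobutyl}-4-methoxy-2H-pyran-2-one | COc1cc(CC(=O)CC(=O)c2ccc(Oc3c(OCc4ccccc4)cc4oc(-c5ccc(OCc6ccccc6)cc5)cc(=O)c4c3O)cc2)oc(=O)c1 | intermediate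
8 | methyl (2E)-9-[4-({7-(benzyloxy)-2-[4-(benzyloxy)phenyl]-5-hydroxy-4-oxo-4H-chromen-6-yl}oxy)phenyl]-3-methoxy-5,7,9-trioxonon-2-enoate, drawn as the keto tautomer | COC(=O)/C=C(/OC)CC(=O)CC(=O)CC(=O)c1ccc(Oc2c(OCc3ccccc3)cc3oc(-c4ccc(OCc5ccccc5)cc4)cc(=O)c3c2O)cc1 | intermediate (not isolated)
9 | 1-[4-({7-(benzyloxy)-2-[4-(benzyloxy)phenyl]-5-hydroxy-4-oxo-4H-chromen-6-yl}oxy)phenyl]-3-(2,6-dihydroxy-4-methoxyphenyl)propane-1,3-dione | COc1cc(O)c(C(=O)CC(=O)c2ccc(Oc3c(OCc4ccccc4)cc4oc(-c5ccc(OCc6ccccc6)cc5)cc(=O)c4c3O)cc2)c(O)c1 | intermediate (not isolated)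
10 | 7'',4'''-di-O-benzylneocryptomerin, 7-(benzyloxy)-2-[4-(benzyloxy)phenyl]-5-hydroxy-6-[4-(5-hydroxy-7-methoxy-4-oxo-4H-chromen-2-yl)phenoxy]-4H-chromen-4-one | COc1cc(O)c2c(=O)cc(-c3ccc(Oc4c(OCc5ccccc5)cc5oc(-c6ccc(OCc7ccccc7)cc6)cc(=O)c5c4O)cc3)oc2c1 | intermediate
11 | neocryptomerin, 5,7-dihydroxy-6-[4-(5-hydroxy-7-methoxy-4-oxo-4H-chromen-2-yl)phenoxy]-2-(4-hydroxyphenyl)-4H-chromen-4-one | COc1cc(O)c2c(=O)cc(-c3ccc(Oc4c(O)cc5oc(-c6ccc(O)cc6)cc(=O)c5c4O)cc3)oc2c1 | target

Total step count: 6. Longest linear sequence: 5 steps (steps 1, 2, 4, 5 and 6 from scutellarein; the pyranone branch, steps 3 to 6, has four).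

Steps most likely to fail

Step 5. The released chain may fold in the wrong register, by aldol closure of chain C4 onto the aryl ketone or of C2 onto the C7 ketone. Methoxide may also cleave the 1,3-diketone by retro-Claisen reaction, and unreacted triketone may close to a 4-pyranone in the acid stage. The fallback takes ring A ready-made instead of folding it and sets out from compound 4. LiOH in THF–water should give 4-({7-(benzyloxy)-2-[4-(benzyloxy)phenyl]-5-hydroxy-4-oxo-4H-chromen-6-yl}oxy)benzoic acid F1. EDC hydrochloride and DMAP in CH2Cl2 should couple it with commercial 2',6'-dihydroxy-4'-methoxyacetophenone to the aryl ester 2-acetyl-3-hydroxy-5-methoxyphenyl 4-({7-(benzyloxy)-2-[4-(benzyloxy)phenyl]-5-hydroxy-4-oxo-4H-chromen-6-yl}oxy)benzoate F2. KOt-Bu in THF should then effect a Baker-Venkataraman rearrangement, which comes back to the route at compound 9, here isolated, and acetic acid at 100 °C closes it to compound 10 as in the second stage of step 5.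

Step 4. The dianion may be lost by proton transfer, acyl substitution at the electron-rich benzoate may be slow, and the carbanion may attack the lactone or the flavone carbonyl instead. The fallback makes the carbon-carbon bond by aldol addition and the ketone by oxidation, and sets out from compound 2. SNAr with 4-fluorobenzaldehyde (K2CO3, DMF, 90 °C) should give 4-({7-(benzyloxy)-2-[4-(benzyloxy)phenyl]-5-hydroxy-4-oxo-4H-chromen-6-yl}oxy)benzaldehyde F3. The dianion of 6, made as in step 4, should add to it at −78 °C to give the racemic aldol 6-(4-Ar-4-hydroxy-2-oxobutyl)-4-methoxy-2H-pyran-2-one F4. Activated MnO2 in CH2Cl2 should oxidise the benzylic alcohol, which removes the stereocentre and comes back to the route at compound 7.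

Step 2. Substitution may be sluggish because the 6-phenoxide is flanked on both sides and the ester is only a moderate activator. Carbonate and adventitious water may hydrolyse the ester, and the 5,6-dihydroxy system may be oxidised by air. The fallback is a copper-catalysed Ullmann ether synthesis from compound 2 with methyl 4-iodobenzoate (CuI, picolinic acid, K3PO4, DMSO, 90 °C), which comes back to the route at compound 4 and makes no compound outside the list (F0).

Further compounds
F1 | step 5 | 4-({7-(benzyloxy)-2-[4-(benzyloxy)phenyl]-5-hydroxy-4-oxo-4H-chromen-6-yl}oxy)benzoic acid | OC(=O)c1ccc(Oc2c(OCc3ccccc3)cc3oc(-c4ccc(OCc5ccccc5)cc4)cc(=O)c3c2O)cc1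
F2 | step 5 | 2-acetyl-3-hydroxy-5-methoxyphenyl 4-({7-(benzyloxy)-2-[4-(benzyloxy)phenyl]-5-hydroxy-4-oxo-4H-chromen-6-yl}oxy)benzoate | CC(=O)c1c(O)cc(OC)cc1OC(=O)c1ccc(Oc2c(OCc3ccccc3)cc3oc(-c4ccc(OCc5ccccc5)cc4)cc(=O)c3c2O)cc1
F3 | step 4 | 4-({7-(benzyloxy)-2-[4-(benzyloxy)phenyl]-5-hydroxy-4-oxo-4H-chromen-6-yl}oxy)benzaldehyde | O=Cc1ccc(Oc2c(OCc3ccccc3)cc3oc(-c4ccc(OCc5ccccc5)cc4)cc(=O)c3c2O)cc1
F4 | step 4 | racemic 6-{4-[4-({7-(benzyloxy)-2-[4-(benzyloxy)phenyl]-5-hydroxy-4-oxo-4H-chromen-6-yl}oxy)phenyl]-4-hydroxy-2-oxobutyl}-4-methoxy-2H-pyran-2-one | COc1cc(CC(=O)CC(O)c2ccc(Oc3c(OCc4ccccc4)cc4oc(-c5ccc(OCc6ccccc6)cc5)cc(=O)c4c3O)cc2)oc(=O)c1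
F0 | step 2 | none | none
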